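The resorcinol is treated as a dehydrogenated cyclohexane-1,3-dione: its oxygenated carbons C3 and C5 both lie meta to C1, the ring carbon bearing the (R)-2-hydroxyheptadecyl chain, and this 1,3,5-pattern is what a malonate–enone annulation produces without any regiochemical choice. In a single operation dimethyl malonate adds to the β-carbon of an acyclic (E)-3-en-2-one (ring bond C1–C6) and the methyl-ketone carbon is then acylated by a malonate ester (ring bond C4–C5), closing the only ring. The precursor is (3E,6R)-6-(benzyloxy)henicos-3-en-2-one, whose carbinol centre is set earlier by enantioselective allylation of 1-hexadecanol; decarboxylation, dehydrogenation and debenzylation complete the route.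

Key step: step 4

Remark: for an unbranched aliphatic alcohol the S antipode of the bisphosphine is taken to direct allyl to the Si face of the transient aldehyde (R carbinol); this sense would be confirmed on the first batch by Mosher ester analysis of 4, and the R ligand used should it prove opposite.

Step 1
Reactants: 1 1-hexadecanol; 2 allyl acetate
Product: 4 (4R)-nonadec-1-en-4-ol, via hexadecanal 3 (not isolated)
Conditions: [Ir(cod)Cl]2 (2.5 mol %), (S)-Cl,MeO-BIPHEP (5 mol %), 4-chloro-3-nitrobenzoic acid (10 mol %), Cs2CO3 (20 mol %), excess allyl acetate, THF, 100 °C, sealed tube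
Reagents that add atoms: none
Why: Krische transfer-hydrogenative carbonyl allylation, in which the cyclometallated iridium–bisphosphine benzoate complex dehydrogenates 1 to aldehyde 3, ionises allyl acetate to an allyliridium species and adds it to 3 through a closed chair-like transition state whose S ligand exposes the Si face, so the new carbinol centre should form R under catalyst control (the allyl CH2 outranks the alkyl CH2).

Step 2
Reactants: 4 (4R)-nonadec-1-en-4-ol
Product: 5 (4R)-4-(benzyloxy)nonadec-1-ene
Conditions: NaH, BnBr, Bu4NI (cat.), THF–DMF, 0 °C → rt
Reagents that add atoms: benzyl bromide, BrCc1ccccc1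
Why: Williamson etherification, in which the sodium alkoxide of 4 displaces bromide from benzyl bromide so that the C–O bond at the stereocentre is never broken, and the resulting benzyl ether should tolerate the hot alkoxide, aqueous acid and iodine of steps 4 to 6 better than a silyl ether would.

Step 3
Reactants: 5 (4R)-4-(benzyloxy)nonadec-1-ene; 6 methyl vinyl ketone
Product: 7 (3E,6R)-6-(benzyloxy)henicos-3-en-2-one
Conditions: second-generation Grubbs catalyst (H2IMes)(PCy3)Cl2Ru=CHPh (3 mol %), MVK (3 equiv), CH2Cl2, 40 °C
Reagents that add atoms: none
Why: Olefin cross-metathesis of an unhindered terminal alkene with an electron-poor enone that homodimerises only slowly, which should give the cross product selectively as the E isomer with loss of ethylene (any Z isomer would converge in step 4), the ether and the stereocentre being spectators.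

Step 4
Reactants: 7 (3E,6R)-6-(benzyloxy)henicos-3-en-2-one; 8 dimethyl malonate
Product: 10 methyl 6-[(2R)-2-(benzyloxy)heptadecyl]-2,4-dioxocyclohexane-1-carboxylate, via Michael adduct 9 (not isolated)
Conditions: dimethyl malonate (1.3 equiv), NaOMe (1.15 equiv), MeOH–THF, 0 °C → rt, then reflux; cold 1 M HCl work-up
Reagents that add atoms: none
Why: The preformed sodium enolate of 8 adds to the β-carbon (C4) of enone 7 to give 9 (Michael addition); on heating, methoxide reversibly forms the ketone enolate on the methyl side, whose carbon attacks one malonate ester carbonyl and expels methoxide, and the sequence is driven to completion because 10 is removed as its doubly stabilised 1,3-diketone enolate. The closest known reaction is the malonate–enone Michael–Claisen (Dieckmann-type) annulation by which dimedone and the 5-alkylcyclohexane-1,3-dione precursors of olivetol-type resorcinols are made. The six-membered carbocycle is closed by a 6-exo-trig acyl substitution (enolate carbon onto the ester C=O, the enolate double bond lying inside the new ring). The two ring stereocentres created (C1 and C6) are not controlled and the product is an epimeric, largely enolised mixture, which does not matter because C1 loses its ester in step 5 and both carbons become sp2 in step 6, while the carbinol centre lies outside the reacting atoms and is unchanged. The selectivity needed is conjugate addition ahead of γ-deprotonation of 7 (which could expel benzyloxide to a dienone) and closure from the methyl side only: the first is secured by running the Michael stage cold with malonate in excess over methoxide and by the poor leaving ability of an alkoxide, the second by ring size, since the C3 enolate could only reach an ester through a four-membered ring.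

Step 5
Reactants: 10 methyl 6-[(2R)-2-(benzyloxy)heptadecyl]-2,4-dioxocyclohexane-1-carboxylate
Product: 12 5-[(2R)-2-(benzyloxy)heptadecyl]cyclohexane-1,3-dione, via keto acid 11 (not isolated)
Conditions: 2 M NaOH aq, MeOH, reflux; then HCl to pH 2, 70 °C
Reagents that add atoms: none
Why: Ester saponification followed by acidification gives the β-keto acid 11, which should decarboxylate through the usual cyclic six-membered transition state on gentle warming (as in the preparation of dimedone), the dione enolate resisting retro-Claisen cleavage in base, the benzyl ether and carbinol centre being inert, and the C1 ring stereocentre disappearing.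

Step 6
Reactants: 12 5-[(2R)-2-(benzyloxy)heptadecyl]cyclohexane-1,3-dione
Product: 14 5-[(2R)-2-(benzyloxy)heptadecyl]benzene-1,3-diol, via 4-iodo dione 13 (not isolated)
Conditions: I2 (20 mol %), DMSO, 80 °C; aq Na2S2O3 work-up
Reagents that add atoms: none
Why: Iodine-catalysed dehydrogenative aromatisation with DMSO as terminal oxidant, in which the enolised dione is iodinated at C4 to give 13, HI is lost across C4–C5 and the resulting ene-dione tautomerises irreversibly to the resorcinol while DMSO returns HI to I2, the benzyl ether keeping the secondary carbinol from oxidation and the remaining ring stereocentre being erased.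

Step 7
Reactants: 14 5-[(2R)-2-(benzyloxy)heptadecyl]benzene-1,3-diol
Product: 15 (2R)-1-(3,5-dihydroxyphenyl)heptadecan-2-ol
Conditions: H2 (1 atm), 10% Pd/C, EtOAc–EtOH, rt
Reagents that add atoms: none
Why: Catalytic hydrogenolysis of the benzyl ether breaks only the O–CH2Ph bond, so the carbinol C–O bond and its R configuration are retained, and the resorcinol ring and alkyl chain are inert to Pd/C and hydrogen at room temperature and atmospheric pressure.

Compound list
1 | 1-hexadecanol | CCCCCCCCCCCCCCCCO | starting material
2 | allyl acetate (prop-2-en-1-yl acetate) | C=CCOC(C)=O | starting material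
3 | hexadecanal | CCCCCCCCCCCCCCCC=O | intermediate
4 | (4R)-nonadec-1-en-4-ol | CCCCCCCCCCCCCCC[C@@H](O)CC=C | intermediate
5 | (4R)-4-(benzyloxy)nonadec-1-ene | CCCCCCCCCCCCCCC[C@@H](OCc1ccccc1)CC=C | intermediate
6 | methyl vinyl ketone (but-3-en-2-one) | C=CC(C)=O | starting material
7 | (3E,6R)-6-(benzyloxy)henicos-3-en-2-one | CCCCCCCCCCCCCCC[C@@H](OCc1ccccc1)C/C=C/C(C)=O | intermediate
8 | dimethyl malonate | COC(=O)CC(=O)OC | starting material
9 | dimethyl 2-[(6R)-6-(benzyloxy)-2-oxohenicosan-4-yl]propanedioate, both C4 epimers | CCCCCCCCCCCCCCC[C@@H](OCc1ccccc1)CC(CC(C)=O)C(C(=O)OC)C(=O)OC | intermediate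
10 | methyl 6-[(2R)-2-(benzyloxy)heptadecyl]-2,4-dioxocyclohexane-1-carboxylate, ring epimers and enol forms | CCCCCCCCCCCCCCC[C@@H](OCc1ccccc1)CC1CC(=O)CC(=O)C1C(=O)OC | intermediate
11 | 6-[(2R)-2-(benzyloxy)heptadecyl]-2,4-dioxocyclohexane-1-carboxylic acid, ring epimers | CCCCCCCCCCCCCCC[C@@H](OCc1ccccc1)CC1CC(=O)CC(=O)C1C(=O)O | intermediate
12 | 5-[(2R)-2-(benzyloxy)heptadecyl]cyclohexane-1,3-dione | CCCCCCCCCCCCCCC[C@@H](OCc1ccccc1)CC1CC(=O)CC(=O)C1 | intermediate
13 | 5-[(2R)-2-(benzyloxy)heptadecyl]-4-iodocyclohexane-1,3-dione, ring epimers | CCCCCCCCCCCCCCC[C@@H](OCc1ccccc1)CC1CC(=O)CC(=O)C1I | intermediate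
14 | 5-[(2R)-2-(benzyloxy)heptadecyl]benzene-1,3-diol | CCCCCCCCCCCCCCC[C@@H](OCc1ccccc1)Cc1cc(O)cc(O)c1 | intermediate
15 | (2R)-1-(3,5-dihydroxyphenyl)heptadecan-2-ol | CCCCCCCCCCCCCCC[C@@H](O)Cc1cc(O)cc(O)c1 | target

Total step count: 7
Longest linear sequence: 7 steps (1 to 15)

Steps most likely to fail

First, step 6. The process at risk is electrophilic iodination of the electron-rich resorcinol as it forms, or stalling at the α-iodo stage, because DMSO keeps regenerating I2. The fallback sets out from 10 and comes back at 14: the ring would be aromatised one stage earlier, while the ester is still attached and deactivates the arene towards further halogenation. The sodium enolate of 10 in DMF would be treated with one equivalent of Br2 at 0 °C and then warmed to about 80 °C, which should give, without isolation, methyl 6-[(2R)-2-(benzyloxy)heptadecyl]-5-bromo-2,4-dioxocyclohexane-1-carboxylate F1 and, after loss of HBr and tautomerisation, methyl 6-[(2R)-2-(benzyloxy)heptadecyl]-2,4-dihydroxybenzoate F2. Saponification with hot aqueous NaOH would give 6-[(2R)-2-(benzyloxy)heptadecyl]-2,4-dihydroxybenzoic acid F3, which as an ortho,para-dihydroxybenzoic acid should lose CO2 on acidification and warming to give 14.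

Second, step 4. The process at risk is γ-deprotonation of the enone by methoxide with vinylogous β-elimination of benzyloxide, or reversal of the Michael addition during the hot Claisen stage. The fallback sets out from 7 and 8 and comes back at 10: the two bond formations would be separated. The Michael addition would be run under solid–liquid phase-transfer conditions (K2CO3, catalytic Bu4NBr, toluene, rt), where no strong base meets the enone, and the adduct 9 would be isolated. Compound 9, which no longer has a leaving group β to any acidic position, would then be closed in a discrete Dieckmann-type step (NaOMe, MeOH–THF, reflux, with a little added dimethyl malonate to recapture any enone released by retro-Michael reaction), and acidic work-up would give 10 (no new compound: F0).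

Third, step 1. The process at risk is insufficient enantioselectivity or stalled dehydrogenation with the waxy C16 alcohol, or an induction sense opposite to the one assumed. The fallback sets out from 1 and comes back at 4: the alcohol would be oxidised to hexadecanal 3, now isolated (TEMPO, PhI(OAc)2, CH2Cl2). Aldehyde 3 would be allylated at −78 °C in Et2O with (−)-Ipc2B(allyl), prepared from (−)-Ipc2BOMe and allylMgBr (Brown allylation, reagent-controlled Si-face attack through a chair six-membered transition state), followed by NaOH/H2O2 work-up to 4 (no new compound: F0).

Further compounds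
F1 | step 6 | methyl 6-[(2R)-2-(benzyloxy)heptadecyl]-5-bromo-2,4-dioxocyclohexane-1-carboxylate | CCCCCCCCCCCCCCC[C@@H](OCc1ccccc1)CC1C(Br)C(=O)CC(=O)C1C(=O)OC
F2 | step 6 | methyl 6-[(2R)-2-(benzyloxy)heptadecyl]-2,4-dihydroxybenzoate | CCCCCCCCCCCCCCC[C@@H](OCc1ccccc1)Cc1cc(O)cc(O)c1C(=O)OC
F3 | step 6 | 6-[(2R)-2-(benzyloxy)heptadecyl]-2,4-dihydroxybenzoic acid | CCCCCCCCCCCCCCC[C@@H](OCc1ccccc1)Cc1cc(O)cc(O)c1C(=O)O
F0 | step 4 | none | none
F0 | step 1 | none | none
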